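**Retrosynthetic overview**
1. The target comes from its ring-B tri-O-methyl ether by BCl3 ether cleavage, with no skeletal change.
2. Rings A and C are disconnected together. Ring A goes back to a 2-pyrone by a retro-Claisen cut of C5–C6. Ring C is opened by a retro-hetero-Diels–Alder cut of O1–C2 and C3–C4.
3. This leaves three pieces: an (E)-styrene carrying ring B, formaldehyde (C4), and a 4-hydroxy-6-(2-oxoalkyl)-2-pyrone that holds all six carbons of ring A plus the isovaleryl chain.
4. The styrene comes from diformylphloroglucinol and isovaleraldehyde, and the dialdehyde from phloroglucinol. The pyrone comes from triacetic acid lactone and methyl isovalerate.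
5. Ring order: ring B is bought. Ring C (which sets C2 and C3) and then ring A are made in one flask.

Ring letters and numbering: ring A is the acylphloroglucinol ring, ring B the diformylphloroglucinol ring, ring C the dihydropyran. Chroman numbering is O1, C2 (aryl), C3 (isopropyl), C4 (CH2). The target is the trans-(2R,3S) isomer, C25H28O9.

Assumption: the (R)-configured phosphoric acid is taken to give the (2R,3S) adduct. If the first run gives the antipode, the equally available (S)-acid is used and nothing else changes.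

Step 1
Reactants: 1 benzene-1,3,5-triol (phloroglucinol)
Product: 3 2,4,6-trihydroxybenzene-1,3-dicarbaldehyde, via bis(iminium) dichloride 2 (not isolated)
Conditions: POCl3 (2.5 equiv), DMF (2.5 equiv), 1,4-dioxane, 0 °C to rt; then ice–water
Reagents that add atoms: N,N-dimethylformamide CN(C)C=O; water O
Why: Double Vilsmeier–Haack formylation, in which phloroglucinol takes up two chloroiminium ions, the two iminium groups switch off the third position, and water hydrolyses both to aldehydes; no stereocentre is formed.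

Step 2
Reactants: 3 2,4,6-trihydroxybenzene-1,3-dicarbaldehyde; 4 3-methylbutanal (isovaleraldehyde)
Product: 6 2,4,6-trihydroxy-5-[(E)-3-methylbut-1-en-1-yl]benzene-1,3-dicarbaldehyde, via ortho-quinone methide 5 (not isolated)
Conditions: 4 (3 equiv), AcOH, conc. HCl (cat.), 75 °C, 0.02 M
Reagents that add atoms: none
Why: Acid-mediated Knoevenagel-type condensation at the only free ring carbon gives 5, which re-aromatises by a 1,5-hydrogen shift (the dehydrative alkenylation that turns lawsone and isovaleraldehyde into isolapachol), high dilution keeps 6 from adding to 5, and reversible protonation funnels the alkene to the more stable E isomer.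

Step 3
Reactants: 7 4-hydroxy-6-methyl-2H-pyran-2-one (triacetic acid lactone); 8 methyl 3-methylbutanoate (methyl isovalerate)
Product: 10 4-hydroxy-6-(4-methyl-2-oxopentyl)-2H-pyran-2-one, via dilithiated pyrone 9 (not isolated)
Conditions: LDA (3.2 equiv), THF, −78 to −20 °C; then 8 (1.0 equiv), −78 to 0 °C; 1 M HCl
Reagents that add atoms: none
Why: Crossed Claisen acylation of the C6-methyl carbanion of dianion 9, the most nucleophilic site of the pyrone, in which the third equivalent of base stores the more acidic product as its enolate and so stops a second acylation; no stereocentre is formed.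

Step 4
Reactants: 6 2,4,6-trihydroxy-5-[(E)-3-methylbut-1-en-1-yl]benzene-1,3-dicarbaldehyde; 10 4-hydroxy-6-(4-methyl-2-oxopentyl)-2H-pyran-2-one; 11 formaldehyde (used as paraformaldehyde)
Product: 16 5-[(2R,3S)-5,7-dihydroxy-6-(3-methylbutanoyl)-3-(propan-2-yl)-3,4-dihydro-2H-chromen-2-yl]-2,4,6-trimethoxybenzene-1,3-dicarbaldehyde, via methylenepyrandione 12 (not isolated), via cycloadduct 13 (not isolated), via tri-O-methyl cycloadduct 14 (not isolated), via ring-opened methyl ester 15 (not isolated)
Conditions: 6 (1.0 equiv), 11 (2 equiv), (R)-3,3'-bis(2,4,6-triisopropylphenyl)-1,1'-binaphthyl-2,2'-diyl hydrogen phosphate (10 mol %), 4 Å MS, ClCH2CH2Cl, 25–35 °C, 10 (1.3 equiv) added over 6 h; then Me3SiCHN2, MeOH, 0 °C; then Mg(OMe)2 (10 equiv), MeOH, 65 °C; 1 M HCl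
Reagents that add atoms: (trimethylsilyl)diazomethane C[Si](C)(C)C=[N+]=[N-]
Why: Proposed new method: Knoevenagel condensation of 10 and 11 gives heterodiene 12, which undergoes an inverse-electron-demand hetero-Diels–Alder reaction with 6 inside the chiral phosphoric acid (its acidic OH on the C4 carbonyl of 12, its phosphoryl oxygen on the one ortho-OH of 6 that has no formyl partner, since three OH groups face only two formyl acceptors), so that CH2 bonds to the nucleophilic β-carbon and O to the benzylic carbon, the E geometry is carried suprafacially into the trans C2/C3 relationship and the catalyst pocket selects the face pair giving 2R,3S (closest known types: phosphoric-acid-catalysed [4+2] reactions of ortho-quinone methides with ortho-hydroxystyrenes, and thermal trapping of 3-methylenechroman-2,4-dione by styrenes); neutral diazoalkane O-methylation, feasible because every ring-B OH is ortho or para to two formyl groups and acidic enough to protonate the reagent despite chelation, then removes the phenols that would expel O1 and erase C3 under base, after which Mg(OMe)2 opens the lactone to 15, whose magnesium β-diketonate carbon closes onto the ester (Claisen/Dieckmann cyclisation, closest known type: tetraacetic acid lactone to phloracetophenone) to build ring A with O1 fixed para to the acyl group, neither stereocentre being acidic or ionisable at that stage.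

Step 5
Reactants: 16 5-[(2R,3S)-5,7-dihydroxy-6-(3-methylbutanoyl)-3-(propan-2-yl)-3,4-dihydro-2H-chromen-2-yl]-2,4,6-trimethoxybenzene-1,3-dicarbaldehyde
Product: 17 5-[(2R,3S)-5,7-dihydroxy-6-(3-methylbutanoyl)-3-(propan-2-yl)-3,4-dihydro-2H-chromen-2-yl]-2,4,6-trihydroxybenzene-1,3-dicarbaldehyde
Conditions: BCl3 (8 equiv), CH2Cl2, −78 to 0 °C; then H2O
Reagents that add atoms: none
Why: Chelation-directed aryl methyl ether cleavage, in which BCl3 binds the formyl oxygens and cleaves the methoxy groups ortho to them (all three qualify) while the complexed, electron-poor ring B cannot stabilise a cation at C2, so the benzylic C2–O1 bond and both stereocentres stay untouched, as in the 5-O-demethylation of methoxyflavanones.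

**Compound list**
1 | benzene-1,3,5-triol (phloroglucinol) | Oc1cc(O)cc(O)c1 | starting material
2 | 2,4-bis[(dimethyliminio)methyl]benzene-1,3,5-triol dichloride | C[N+](C)=Cc1c(O)cc(O)c(C=[N+](C)C)c1O.[Cl-].[Cl-] | intermediate
3 | 2,4,6-trihydroxybenzene-1,3-dicarbaldehyde | O=Cc1c(O)cc(O)c(C=O)c1O | intermediate
4 | 3-methylbutanal | CC(C)CC=O | starting material
5 | 2,4-dihydroxy-5-(3-methylbutylidene)-6-oxocyclohexa-1,3-diene-1,3-dicarbaldehyde (ortho-quinone methide of ring B) | CC(C)CC=C1C(=O)C(C=O)=C(O)C(C=O)=C1O | intermediate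
6 | 2,4,6-trihydroxy-5-[(E)-3-methylbut-1-en-1-yl]benzene-1,3-dicarbaldehyde | CC(C)/C=C/c1c(O)c(C=O)c(O)c(C=O)c1O | intermediate
7 | 4-hydroxy-6-methyl-2H-pyran-2-one | CC1=CC(O)=CC(=O)O1 | starting material
8 | methyl 3-methylbutanoate | COC(=O)CC(C)C | starting material
9 | dilithium salt of 7 (4-oxide, 6-methanide) | [Li+].[Li+].[CH2-]C1=CC([O-])=CC(=O)O1 | intermediate
10 | 4-hydroxy-6-(4-methyl-2-oxopentyl)-2H-pyran-2-one | CC(C)CC(=O)CC1=CC(O)=CC(=O)O1 | intermediate
11 | formaldehyde (paraformaldehyde) | C=O | starting material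
12 | 3-methylidene-6-(4-methyl-2-oxopentyl)-2H-pyran-2,4(3H)-dione | CC(C)CC(=O)CC1=CC(=O)C(=C)C(=O)O1 | intermediate
13 | (2R,3S)-2-(3,5-diformyl-2,4,6-trihydroxyphenyl)-7-(4-methyl-2-oxopentyl)-3-(propan-2-yl)-3,4-dihydro-2H,5H-pyrano[4,3-b]pyran-5-one | CC(C)CC(=O)CC1=CC2=C(C[C@@H](C(C)C)[C@H](c3c(O)c(C=O)c(O)c(C=O)c3O)O2)C(=O)O1 | intermediate
14 | (2R,3S)-2-(3,5-diformyl-2,4,6-trimethoxyphenyl)-7-(4-methyl-2-oxopentyl)-3-(propan-2-yl)-3,4-dihydro-2H,5H-pyrano[4,3-b]pyran-5-one | CC(C)CC(=O)CC1=CC2=C(C[C@@H](C(C)C)[C@H](c3c(OC)c(C=O)c(OC)c(C=O)c3OC)O2)C(=O)O1 | intermediate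
15 | methyl (2R,3S)-2-(3,5-diformyl-2,4,6-trimethoxyphenyl)-6-(6-methyl-2,4-dioxoheptyl)-3-(propan-2-yl)-3,4-dihydro-2H-pyran-5-carboxylate (present as its magnesium enolate) | CC(C)CC(=O)CC(=O)CC1=C(C[C@@H](C(C)C)[C@H](c2c(OC)c(C=O)c(OC)c(C=O)c2OC)O1)C(=O)OC | intermediate
16 | 5-[(2R,3S)-5,7-dihydroxy-6-(3-methylbutanoyl)-3-(propan-2-yl)-3,4-dihydro-2H-chromen-2-yl]-2,4,6-trimethoxybenzene-1,3-dicarbaldehyde | CC(C)CC(=O)c1c(O)cc2c(c1O)C[C@@H](C(C)C)[C@H](c1c(OC)c(C=O)c(OC)c(C=O)c1OC)O2 | intermediate
17 | 5-[(2R,3S)-5,7-dihydroxy-6-(3-methylbutanoyl)-3-(propan-2-yl)-3,4-dihydro-2H-chromen-2-yl]-2,4,6-trihydroxybenzene-1,3-dicarbaldehyde | CC(C)CC(=O)c1c(O)cc2c(c1O)C[C@@H](C(C)C)[C@H](c1c(O)c(C=O)c(O)c(C=O)c1O)O2 | target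

Total step count: 5. Longest linear sequence: 4 steps (1 → 3 → 6 → 16 → 17).

**Steps most likely to fail**

Step 4 is the most exposed. A second molecule of 10 can drain 12, the catalyst–substrate pair is untested, and three reactions share one flask. The fallback buys ring A as an arene instead of building it, and needs neither capping nor step 5. It sets out from 1, 6 and 11 and comes back at 17. Friedel–Crafts acylation of 1 with isovaleryl chloride and AlCl3 gives 3-methyl-1-(2,4,6-trihydroxyphenyl)butan-1-one F3. Under the same phosphoric acid, F3, 11 and 6 give the ortho-quinone methide 3,5-dihydroxy-6-methylidene-4-(3-methylbutanoyl)cyclohexa-2,4-dien-1-one F4, which adds to 6 and gives 17 directly. The price is the 8-acyl regioisomer, which has to be removed by preparative HPLC.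

Step 2 is second. Alkene 6 can be consumed by its own precursor 5 to give dimers before it is isolated. The fallback traps 5 and eliminates later instead of relying on the hydrogen shift. It sets out from 3 and 4 and comes back at 6. Condensation in the presence of thiophenol (NaOAc, AcOH, 60 °C) intercepts 5 as racemic 2,4,6-trihydroxy-5-[3-methyl-1-(phenylsulfanyl)butyl]benzene-1,3-dicarbaldehyde F1. NaIO4 in aqueous MeOH then gives 5-[1-(benzenesulfinyl)-3-methylbutyl]-2,4,6-trihydroxybenzene-1,3-dicarbaldehyde F2. Thermal syn-elimination (toluene, 80 °C, P(OMe)3 as sulfenic acid trap) gives 6.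

Step 5 is third. Cleavage may stop short of three ethers, or the Lewis acid may open C2–O1. The fallback uses hydrogenolysis in place of a Lewis acid. It sets out from 13 and comes back at 17.
- In the flask of step 4, phenyldiazomethane replaces Me3SiCHN2 and gives (2R,3S)-2-[2,4,6-tris(benzyloxy)-3,5-diformylphenyl]-7-(4-methyl-2-oxopentyl)-3-(propan-2-yl)-3,4-dihydro-2H,5H-pyrano[4,3-b]pyran-5-one F5.
- Mg(OMe)2 takes F5 through methyl (2R,3S)-2-[2,4,6-tris(benzyloxy)-3,5-diformylphenyl]-6-(6-methyl-2,4-dioxoheptyl)-3-(propan-2-yl)-3,4-dihydro-2H-pyran-5-carboxylate F6.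
- F6 closes to 2,4,6-tris(benzyloxy)-5-[(2R,3S)-5,7-dihydroxy-6-(3-methylbutanoyl)-3-(propan-2-yl)-3,4-dihydro-2H-chromen-2-yl]benzene-1,3-dicarbaldehyde F7.
- H2 (1 atm), Pd(OH)2/C, EtOAc frees the three phenols and gives 17.

**Further compounds**
F1 | step 2 | 2,4,6-trihydroxy-5-[3-methyl-1-(phenylsulfanyl)butyl]benzene-1,3-dicarbaldehyde (racemic) | CC(C)CC(Sc1ccccc1)c1c(O)c(C=O)c(O)c(C=O)c1O
F2 | step 2 | 5-[1-(benzenesulfinyl)-3-methylbutyl]-2,4,6-trihydroxybenzene-1,3-dicarbaldehyde (mixture of stereoisomers) | CC(C)CC(S(=O)c1ccccc1)c1c(O)c(C=O)c(O)c(C=O)c1O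
F3 | step 4 | 3-methyl-1-(2,4,6-trihydroxyphenyl)butan-1-one | CC(C)CC(=O)c1c(O)cc(O)cc1O
F4 | step 4 | 3,5-dihydroxy-6-methylidene-4-(3-methylbutanoyl)cyclohexa-2,4-dien-1-one | CC(C)CC(=O)C1=C(O)C(=C)C(=O)C=C1O
F5 | step 5 | (2R,3S)-2-[2,4,6-tris(benzyloxy)-3,5-diformylphenyl]-7-(4-methyl-2-oxopentyl)-3-(propan-2-yl)-3,4-dihydro-2H,5H-pyrano[4,3-b]pyran-5-one | CC(C)CC(=O)CC1=CC2=C(C[C@@H](C(C)C)[C@H](c3c(OCc4ccccc4)c(C=O)c(OCc4ccccc4)c(C=O)c3OCc3ccccc3)O2)C(=O)O1
F6 | step 5 | methyl (2R,3S)-2-[2,4,6-tris(benzyloxy)-3,5-diformylphenyl]-6-(6-methyl-2,4-dioxoheptyl)-3-(propan-2-yl)-3,4-dihydro-2H-pyran-5-carboxylate | CC(C)CC(=O)CC(=O)CC1=C(C[C@@H](C(C)C)[C@H](c2c(OCc3ccccc3)c(C=O)c(OCc3ccccc3)c(C=O)c2OCc2ccccc2)O1)C(=O)OC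
F7 | step 5 | 2,4,6-tris(benzyloxy)-5-[(2R,3S)-5,7-dihydroxy-6-(3-methylbutanoyl)-3-(propan-2-yl)-3,4-dihydro-2H-chromen-2-yl]benzene-1,3-dicarbaldehyde | CC(C)CC(=O)c1c(O)cc2c(c1O)C[C@@H](C(C)C)[C@H](c3c(OCc4ccccc4)c(C=O)c(OCc4ccccc4)c(C=O)c3OCc3ccccc3)O2
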